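**Plan**

1. Retrosynthesis: remove the C8 angelate and the two late unsaturations (C11=C13, C2=C3), then cut C3–C4 and C1–C10 together. This excises C1–C3 as one allyl-alcohol-level unit and leaves a monocyclic 2-methyleneoxepane fused to the γ-lactone (enol ether at C10, ethynyl at C5).
2. The oxepane is unravelled at O–C10 (alkynol cycloisomerization), C8–C9 (propargylation), C4–C5 (alkynylation) and C7–C8 (radical conjugate addition), back to (S)-5-(hydroxymethyl)furan-2(5H)-one.
3. Forward order of rings: γ-lactone (chiral pool) → oxepane (step 9) → oxepinone ring and, by the same bond, the ten-membered carbocycle (step 10); then C11=C13, C2=C3 and the ester.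
4. Enabling feature: the ether oxygen bridging C5 and C10 holds a terminal alkyne (future C4=C15) and an enol ether (C10=C14, a latent oxocarbenium) one atom apart. A three-carbon aldehyde arm grown on the alkyne can therefore reach C10 only from the face of the C5 substituent. C1 and C10 are both acceptor carbons, so their union needs the acyl carbon reversed in polarity (carbene–aldehyde adduct).
5. Stereochemistry: C6 from the starting lactone; C7 trans to C6 by substrate control; C5 and C8 by reagent and catalyst control; C10 by the bridging tether in the key step; the Z ester geometry from angelic acid.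

Key step: step 10

Remark: locants C1–C15 are those of the germacranolide skeleton of the target (C1 ketone, C4 bearing C15, C5–O–C10 bridge, C6/C7 lactone with C11–C13, C8 ester, C10 bearing C14) and are used for all intermediates. The facial sense of the chiral controllers in steps 3 and 6 is assumed to follow the parent reactions; the antipodal controller would be used if the other carbinol epimer forms.

**Step 1**
Reactants: 1 (S)-5-(hydroxymethyl)furan-2(5H)-one; 2 1,3-dioxolane
Product: 3 (4S,5S)-4-(1,3-dioxolan-2-yl)-5-(hydroxymethyl)dihydrofuran-2(3H)-one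
Conditions: benzophenone (0.15 equiv), 2 as solvent, hν (350 nm), 10 °C
Reagents that add atoms: none
Why: triplet benzophenone abstracts the acetal hydrogen of 2 and the nucleophilic 2-dioxolanyl radical should add in Giese fashion to C7 of the butenolide anti to the C6 substituent, setting the trans C6/C7 relationship and bringing in C8 as a masked aldehyde.

**Step 2**
Reactants: 3
Product: 4 (2S,3S)-3-(1,3-dioxolan-2-yl)-5-oxotetrahydrofuran-2-carbaldehyde
Conditions: Dess–Martin periodinane (1.2 equiv), NaHCO3, CH2Cl2, 0 °C to rt; used crude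
Reagents that add atoms: none
Why: buffered Dess–Martin oxidation of the primary alcohol should give the C5 aldehyde without epimerizing C6 or opening the acetal.

**Step 3**
Reactants: 4; 5 ethynyltrimethylsilane
Product: 6 (4S,5S)-4-(1,3-dioxolan-2-yl)-5-[(1S)-1-hydroxy-3-(trimethylsilyl)prop-2-yn-1-yl]dihydrofuran-2(3H)-one
Conditions: Zn(OTf)2 (1.5 equiv), (1S,2R)-2-(dimethylamino)-1-phenylpropan-1-ol (1.6 equiv), Et3N (1.6 equiv), toluene, rt
Reagents that add atoms: none
Why: amino alcohol-controlled addition of the zinc acetylide to the aldehyde (asymmetric alkynylation) forms C4–C5, and the ligand should deliver the alkyne to the face that gives the 5S carbinol, overriding the bias of the α-oxygenated centre.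

**Step 4**
Reactants: 6
Product: 7 (1S)-1-[(2S,3S)-3-(1,3-dioxolan-2-yl)-5-oxotetrahydrofuran-2-yl]-3-(trimethylsilyl)prop-2-yn-1-yl acetate
Conditions: Ac2O, pyridine, 4-(dimethylamino)pyridine (0.05 equiv), CH2Cl2, 0 °C
Reagents that add atoms: acetic anhydride CC(=O)OC(C)=O
Why: acetylation by nucleophilic catalysis masks the C5 hydroxyl during the C8 chemistry with a group that leaves later together with the alkynyl silyl group.

**Step 5**
Reactants: 7
Product: 8 (1S)-1-[(2S,3S)-3-formyl-5-oxotetrahydrofuran-2-yl]-3-(trimethylsilyl)prop-2-yn-1-yl acetate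
Conditions: HCl (1 M aq.)/THF 1:3, rt; used crude
Reagents that add atoms: water O
Why: acid-catalysed acetal hydrolysis frees the C8 aldehyde; the acetate and C-silyl group are acid-stable and the trans C6/C7 arrangement is the thermodynamic one, so C7 should hold.

**Step 6**
Reactants: 8; 9 4,4,5,5-tetramethyl-2-(propa-1,2-dien-1-yl)-1,3,2-dioxaborolane
Product: 10 (1S)-1-[(2S,3R)-3-[(1R)-1-hydroxybut-3-yn-1-yl]-5-oxotetrahydrofuran-2-yl]-3-(trimethylsilyl)prop-2-yn-1-yl acetate
Conditions: (R)-3,3'-bis(2,4,6-triisopropylphenyl)-1,1'-binaphthalene-2,2'-diyl hydrogen phosphate (0.1 equiv), 4 Å molecular sieves, toluene, −20 °C; aqueous work-up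
Reagents that add atoms: none
Why: chiral phosphoric acid-catalysed allenylboration (SE2' propargylation through a closed six-membered transition state) forms C8–C9 and should set 8R by catalyst control under neutral conditions that do not trigger β-elimination of the lactone oxygen.

**Step 7**
Reactants: 10
Product: 11 (1S)-1-[(2S,3S)-3-[(1R)-1-(tert-butyldimethylsilyloxy)but-3-yn-1-yl]-5-oxotetrahydrofuran-2-yl]-3-(trimethylsilyl)prop-2-yn-1-yl acetate
Conditions: TBSOTf (1.3 equiv), 2,6-lutidine (2 equiv), CH2Cl2, −78 °C
Reagents that add atoms: tert-butyldimethylsilyl trifluoromethanesulfonate CC(C)(C)[Si](C)(C)OS(=O)(=O)C(F)(F)F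
Why: silylation of the C8 hydroxyl prevents its 5-endo attack on the neighbouring alkyne in step 9 and the silyl ether should last until step 15.

**Step 8**
Reactants: 11
Product: 12 (4S,5S)-4-[(1R)-1-(tert-butyldimethylsilyloxy)but-3-yn-1-yl]-5-[(1S)-1-hydroxyprop-2-yn-1-yl]dihydrofuran-2(3H)-one
Conditions: K2CO3 (0.5 equiv), MeOH, 0 °C; pH 7 buffer work-up
Reagents that add atoms: none
Why: carbonate-catalysed methanolysis (transesterification and protiodesilylation) should remove the acetate and the alkynyl silyl group together, leaving the silyl ether and the γ-lactone.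

**Step 9**
Reactants: 12
Product: 13 oxepane enol ether: γ-lactone (O on C6; C7–C11H2–C12=O) trans-fused to a 2-methyleneoxepane (ring O–C5–C6–C7–C8–C9–C10; C10=C14H2); ethynyl on C5; TBS ether on C8; 5S,6S,7S,8R
Conditions: [(2-biphenylyl)(tBu)2PAu(NCMe)]SbF6 (0.05 equiv), CH2Cl2 (0.01 M), rt; Et3N quench; Et3N-deactivated silica
Reagents that add atoms: none
Why: gold-catalysed alkynol cycloisomerization (anti-oxyauration, then protodeauration) should add the only free hydroxyl, at C5, to the internal carbon C10 of the homopropargylic alkyne in the 7-exo-dig mode; no hydroxyl can reach the C4 alkyne.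

**Step 10**
Reactants: 13; 14 allyloxytrimethylsilane
Product: 17 bridged ketone: 11-oxabicyclo[4.4.1]undecane core (C5–O–C10) bearing the C1 ketone; C2H2–C3H2; C4=C15H2; C10 methyl; TBS ether on C8; saturated γ-lactone; 5S,6S,7S,8R,10S, via silyl enol ether 15 (not isolated), via aldehyde 16 (not isolated)
Conditions: [CpRu(MeCN)3]PF6 (0.1 equiv), 14 (3 equiv), acetone, rt; concentrate; then MeOH (3 equiv), 2-(2,4,6-trimethylphenyl)-6,7-dihydro-5H-pyrrolo[2,1-c][1,2,4]triazol-2-ium chloride (0.2 equiv), 1,8-diazabicyclo[5.4.0]undec-7-ene (0.2 equiv), toluene (0.01 M), 90 °C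
Reagents that add atoms: none
Why: Proposed new method: the cationic ruthenium catalyst joins the terminal alkyne of 13 and the alkene of 14 through a ruthenacyclopentene (C3–C4 formed at the internal alkyne carbon; β-hydride loss from C1 and reductive elimination put that hydrogen on C15), and after methanolysis of silyl enol ether 15 the triazolylidene adds to aldehyde 16 to give a hydroxy-enamine acyl-anion equivalent whose C1 attacks C10 of the enol ether while its hydroxyl proton goes to C14, forming C1–C10 and releasing the carbene. The closest known reactions are the ruthenium-catalysed Alder-ene-type coupling of alkynes with allylic alcohols and ethers to γ,δ-unsaturated carbonyl compounds and the carbene-catalysed intramolecular hydroacylation of enol ethers and unactivated alkenes (five- and six-membered rings from aromatic aldehydes); running them as a relay in one flask and closing a bridged seven-membered ring from an aliphatic aldehyde are the new elements. The oxepinone ring closes 7-exo-trig onto the exocyclic enol ether, and since C5 and C10 are already linked through C6–C9 the same bond closes the ten-membered carbocycle of the 11-oxabicyclo[4.4.1]undecane. The quaternary centre C10 is controlled by the tether: the acyl arm hangs from C5, so C1 can reach only the syn face of C10=C14, which should give 10S with C14 becoming the methyl group on the opposite face. The step needs branched regioselectivity in the ruthenium coupling, which the preference of the alkyne substituent for the position β to ruthenium in the metallacycle should secure, and acyl-anion rather than aldol or homoenolate reactivity, which the saturated C2–C3 link and the absence of any other alkene able to accept the proton in a ring-forming geometry should secure; the aprotic silyl ether 14 keeps alcohol from adding to the enol ether before the carbene stage.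

**Step 11**
Reactants: 17
Product: 18 silyl enol ether of 17: C1(OTBS)=C2; otherwise as 17; 5S,6S,7S,8R,10S
Conditions: TBSOTf (1.2 equiv), Et3N (2.5 equiv), CH2Cl2, −78 to 0 °C
Reagents that add atoms: tert-butyldimethylsilyl trifluoromethanesulfonate CC(C)(C)[Si](C)(C)OS(=O)(=O)C(F)(F)F
Why: soft enolization with a silyl triflate gives the enol ether regiospecifically toward C2 because C10 is quaternary, masking the ketone for step 12 and preparing step 14.

**Step 12**
Reactants: 18
Product: 19 Mannich base: 18 carrying CH2NMe2 on C11 (C11 epimers; inconsequential)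
Conditions: LiN(iPr)2 (1.2 equiv), THF, −78 °C; [Me2N=CH2]I (1.3 equiv), −78 °C; cold aq. NH4Cl
Reagents that add atoms: N,N-dimethylmethyleneiminium iodide C[N+](C)=C.[I-]
Why: the lactone lithium enolate, the only enolate that can form, undergoes Mannich aminomethylation at C11, and at −78 °C the silyl enol ether should not react with the iminium salt.

**Step 13**
Reactants: 19
Product: 21 α-methylene lactone: C11=C13H2; C1(OTBS)=C2; TBS ether on C8; 5S,6S,7S,8R,10S, via ammonium iodide 20 (not isolated)
Conditions: MeI (10 equiv), MeOH, rt; concentrate; then NaHCO3 (sat. aq.), CH2Cl2, rt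
Reagents that add atoms: none
Why: exhaustive N-methylation followed by bicarbonate-induced Hofmann-type (E1cB) elimination should unveil the exocyclic α-methylene lactone, the only alkene possible since C11 carries the single acidic hydrogen.

**Step 14**
Reactants: 21
Product: 22 dienone: C1 ketone; C2=C3; C4=C15H2; C11=C13H2; TBS ether on C8; 5S,6S,7S,8R,10S
Conditions: Pd(OAc)2 (1.2 equiv), MeCN/CH2Cl2, rt to 40 °C
Reagents that add atoms: none
Why: Saegusa–Ito oxidation (palladation of the silyl enol ether at C2, β-hydride elimination from C3) should give the C2=C3 enone, cis by ring constraint and conjugated with C4=C15.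

**Step 15**
Reactants: 22
Product: 23 C8 alcohol of the dienone lactone; 5S,6S,7R,8R,10S
Conditions: HF·pyridine, pyridine, THF, 0 °C to rt
Reagents that add atoms: none
Why: buffered fluoride desilylation should free the C8 hydroxyl without conjugate addition to the dienone or the α-methylene lactone.

**Step 16**
Reactants: 23; 24 angelic acid ((Z)-2-methylbut-2-enoic acid)
Product: 26 target CNP0282559.1 (8-angeloyloxy-5,10-epoxy-1-oxogermacra-2,4(15),11(13)-trien-12,6-olide; 5S,6S,7R,8R,10S), via mixed anhydride 25 (not isolated)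
Conditions: 24 (3 equiv), 2,4,6-trichlorobenzoyl chloride (3 equiv), Et3N (6 equiv), toluene, rt; then 23, 75 °C
Reagents that add atoms: none
Why: Yamaguchi-type esterification through the mixed anhydride, run without a nucleophilic catalyst, should acylate the C8 hydroxyl with retention of the Z (angelate) geometry supplied by 24.

**Compound list**

1 | (S)-5-(hydroxymethyl)furan-2(5H)-one | OC[C@H]1OC(=O)C=C1 | starting material
2 | 1,3-dioxolane | C1COCO1 | starting material
3 | (4S,5S)-4-(1,3-dioxolan-2-yl)-5-(hydroxymethyl)dihydrofuran-2(3H)-one | C1C(=O)O[C@H](CO)[C@H]1C2OCCO2 | intermediate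
4 | (2S,3S)-3-(1,3-dioxolan-2-yl)-5-oxotetrahydrofuran-2-carbaldehyde | C1C(=O)O[C@H](C=O)[C@H]1C2OCCO2 | intermediate
5 | ethynyltrimethylsilane | C#C[Si](C)(C)C | starting material
6 | (4S,5S)-4-(1,3-dioxolan-2-yl)-5-[(1S)-1-hydroxy-3-(trimethylsilyl)prop-2-yn-1-yl]dihydrofuran-2(3H)-one | C1C(=O)O[C@H]([C@@H](O)C#C[Si](C)(C)C)[C@H]1C2OCCO2 | intermediate
7 | (1S)-1-[(2S,3S)-3-(1,3-dioxolan-2-yl)-5-oxotetrahydrofuran-2-yl]-3-(trimethylsilyl)prop-2-yn-1-yl acetate | C1C(=O)O[C@H]([C@@H](OC(C)=O)C#C[Si](C)(C)C)[C@H]1C2OCCO2 | intermediate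
8 | (1S)-1-[(2S,3S)-3-formyl-5-oxotetrahydrofuran-2-yl]-3-(trimethylsilyl)prop-2-yn-1-yl acetate | C1C(=O)O[C@H]([C@@H](OC(C)=O)C#C[Si](C)(C)C)[C@H]1C=O | intermediate
9 | 4,4,5,5-tetramethyl-2-(propa-1,2-dien-1-yl)-1,3,2-dioxaborolane (allenylboronic acid pinacol ester) | C=C=CB1OC(C)(C)C(C)(C)O1 | starting material
10 | (1S)-1-[(2S,3R)-3-[(1R)-1-hydroxybut-3-yn-1-yl]-5-oxotetrahydrofuran-2-yl]-3-(trimethylsilyl)prop-2-yn-1-yl acetate | C1C(=O)O[C@H]([C@@H](OC(C)=O)C#C[Si](C)(C)C)[C@H]1[C@H](O)CC#C | intermediate
11 | (1S)-1-[(2S,3S)-3-[(1R)-1-(tert-butyldimethylsilyloxy)but-3-yn-1-yl]-5-oxotetrahydrofuran-2-yl]-3-(trimethylsilyl)prop-2-yn-1-yl acetate | C1C(=O)O[C@H]([C@@H](OC(C)=O)C#C[Si](C)(C)C)[C@H]1[C@H](O[Si](C)(C)C(C)(C)C)CC#C | intermediate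
12 | (4S,5S)-4-[(1R)-1-(tert-butyldimethylsilyloxy)but-3-yn-1-yl]-5-[(1S)-1-hydroxyprop-2-yn-1-yl]dihydrofuran-2(3H)-one | C1C(=O)O[C@H]([C@@H](O)C#C)[C@H]1[C@H](O[Si](C)(C)C(C)(C)C)CC#C | intermediate
13 | oxepane enol ether: γ-lactone trans-fused (C6/C7) to a 2-methyleneoxepane (C10=C14H2), ethynyl on C5, TBS ether on C8; 5S,6S,7S,8R | C1C(=O)O[C@H]2[C@H]1[C@H](O[Si](C)(C)C(C)(C)C)CC(=C)O[C@H]2C#C | intermediate
14 | allyloxytrimethylsilane | C=CCO[Si](C)(C)C | starting material
15 | silyl enol ether: 13 with the ethynyl group replaced by C4(=C15H2)–C3H2–C2H=C1H–OSiMe3 (E/Z mixture); 5S,6S,7S,8R | C1C(=O)O[C@H]2[C@H]1[C@H](O[Si](C)(C)C(C)(C)C)CC(=C)O[C@H]2C(=C)CC=CO[Si](C)(C)C | intermediate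
16 | aldehyde: 13 with the ethynyl group replaced by C4(=C15H2)–C3H2–C2H2–C1HO; 5S,6S,7S,8R | C1C(=O)O[C@H]2[C@H]1[C@H](O[Si](C)(C)C(C)(C)C)CC(=C)O[C@H]2C(=C)CCC=O | intermediate
17 | bridged ketone: 5,10-epoxy bicycle with C1 ketone, C2H2–C3H2, C4=C15H2, C10 methyl, TBS ether on C8, saturated γ-lactone; 5S,6S,7S,8R,10S | C1C(=O)O[C@H]2[C@H]1[C@H](O[Si](C)(C)C(C)(C)C)C[C@]1(C)O[C@H]2C(=C)CCC1=O | intermediate
18 | silyl enol ether of 17, C1(OTBS)=C2; 5S,6S,7S,8R,10S | C1C(=O)O[C@H]2[C@H]1[C@H](O[Si](C)(C)C(C)(C)C)C[C@]1(C)O[C@H]2C(=C)CC=C1O[Si](C)(C)C(C)(C)C | intermediate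
19 | Mannich base: 18 with CH2NMe2 on C11 (C11 epimers) | CN(C)CC1C(=O)O[C@H]2[C@H]1[C@H](O[Si](C)(C)C(C)(C)C)C[C@]1(C)O[C@H]2C(=C)CC=C1O[Si](C)(C)C(C)(C)C | intermediate
20 | ammonium iodide: 18 with CH2NMe3(+) I(−) on C11 | C[N+](C)(C)CC1C(=O)O[C@H]2[C@H]1[C@H](O[Si](C)(C)C(C)(C)C)C[C@]1(C)O[C@H]2C(=C)CC=C1O[Si](C)(C)C(C)(C)C.[I-] | intermediate
21 | α-methylene lactone with C1(OTBS)=C2 and TBS ether on C8; 5S,6S,7S,8R,10S | C=C1C(=O)O[C@H]2[C@H]1[C@H](O[Si](C)(C)C(C)(C)C)C[C@]1(C)O[C@H]2C(=C)CC=C1O[Si](C)(C)C(C)(C)C | intermediate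
22 | dienone with TBS ether on C8; 5S,6S,7S,8R,10S | C=C1C(=O)O[C@H]2[C@H]1[C@H](O[Si](C)(C)C(C)(C)C)C[C@]1(C)O[C@H]2C(=C)C=CC1=O | intermediate
23 | C8 alcohol of the dienone lactone; 5S,6S,7R,8R,10S | C=C1C(=O)O[C@H]2[C@H]1[C@H](O)C[C@]1(C)O[C@H]2C(=C)C=CC1=O | intermediate
24 | angelic acid, (Z)-2-methylbut-2-enoic acid | C/C=C(/C)C(=O)O | starting material
25 | (Z)-2-methylbut-2-enoic 2,4,6-trichlorobenzoic anhydride | C/C=C(/C)C(=O)OC(=O)c1c(Cl)cc(Cl)cc1Cl | intermediate
26 | CNP0282559.1; 5S,6S,7R,8R,10S | C=C1C(=O)O[C@H]2[C@H]1[C@H](OC(=O)/C(C)=C\C)C[C@]1(C)O[C@H]2C(=C)C=CC1=O | target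

**Step count and risks**

Total step count: 16. Longest linear sequence: 16 steps (from 1).

Steps most likely to fail:

1. Step 10 (proposed new method). The ruthenium coupling may lose its branched regiocontrol, the enol ether may be ketalized or hydrolysed before the carbene stage, or aldol and acyloin oligomerization of the aliphatic aldehyde may outrun the seven-membered closure. The fallback sets out from 13 and returns at 17, using known reaction types. The ruthenium coupling is run alone with allyl alcohol ([CpRu(MeCN)3]PF6, acetone, rt) and aldehyde 16 is isolated. Bu3SnLi (THF, −78 °C) adds to the aldehyde to give α-hydroxystannane F1. Pyridinium p-toluenesulfonate (CH2Cl2, rt) adds the new hydroxyl across the C10 enol ether, the usual way of capping α-hydroxystannanes with enol ethers, here intramolecular, to give bridged stannyl ketal F2. n-BuLi (THF, −78 °C, inverse addition) effects tin–lithium exchange, and the α-alkoxy carbanion should undergo [1,2]-Wittig rearrangement with the ketal carbon C10 migrating from oxygen to C1 with retention (ring contraction from eight to seven members), giving carbinol F3. Dess–Martin oxidation then gives ketone 17.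

2. Step 9. The 7-exo-dig closure may be slow, letting hydration of an alkyne, participation of the silyl ether oxygen, or acid-catalysed loss of the enol ether take over. The fallback sets out from 11 and returns at 13, replacing alkyne activation by ketalization and elimination. (Ph3P)AuNTf2 in wet methanol hydrates the free terminal alkyne of 11 (the silylated alkyne does not react) to methyl ketone F4. K2CO3 in MeOH removes the acetate and the alkynyl silyl group to give hydroxy ketone F5. Pyridinium p-toluenesulfonate with HC(OMe)3 in MeOH closes the cyclic mixed methyl ketal F6, since only the C5 hydroxyl is free. Me3SiOTf and iPr2NEt (CH2Cl2, 0 °C) eliminate methanol to give enol ether 13.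

3. Step 16. The angeloyl unit may isomerize to the tigloyl isomer during activation, or acylation of the hindered C8 hydroxyl may be slow enough for the dienone to decompose. The fallback sets out from 23 and returns at 26. Alcohol 23 is esterified with 2-[bis(2,2,2-trifluoroethoxy)phosphoryl]propanoic acid (N,N'-dicyclohexylcarbodiimide, 4-(dimethylamino)pyridine, CH2Cl2) to phosphonate ester F7. Z-selective Horner–Wadsworth–Emmons (Still–Gennari) olefination with acetaldehyde (KN(SiMe3)2, 18-crown-6, THF, −78 °C) then builds the (Z)-2-methylbut-2-enoate in place, giving 26.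

**Further compounds**

F1 | step 10 | α-hydroxystannane: 16 with C1HO converted to C1H(OH)SnBu3 | C1C(=O)O[C@H]2[C@H]1[C@H](O[Si](C)(C)C(C)(C)C)CC(=C)O[C@H]2C(=C)CCC(O)[Sn](CCCC)(CCCC)CCCC
F2 | step 10 | bridged stannyl ketal: C10(CH3)(O–C5)(O–C1H(SnBu3)) eight-membered cyclic ketal | C1C(=O)O[C@H]2[C@H]1[C@H](O[Si](C)(C)C(C)(C)C)C[C@]3(C)O[C@H]2C(=C)CCC(O3)[Sn](CCCC)(CCCC)CCCC
F3 | step 10 | carbinol: 17 with C1H(OH) in place of the ketone | C1C(=O)O[C@H]2[C@H]1[C@H](O[Si](C)(C)C(C)(C)C)C[C@]1(C)O[C@H]2C(=C)CCC1O
F4 | step 9 | methyl ketone: 11 with C10(=O)CH3 in place of the terminal alkyne | C1C(=O)O[C@H]([C@@H](OC(C)=O)C#C[Si](C)(C)C)[C@H]1[C@H](O[Si](C)(C)C(C)(C)C)CC(C)=O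
F5 | step 9 | hydroxy ketone: F4 without the acetate and the alkynyl silyl group | C1C(=O)O[C@H]([C@@H](O)C#C)[C@H]1[C@H](O[Si](C)(C)C(C)(C)C)CC(C)=O
F6 | step 9 | cyclic mixed methyl ketal: oxepane with C10(CH3)(OCH3), C10 epimers | C1C(=O)O[C@H]2[C@H]1[C@H](O[Si](C)(C)C(C)(C)C)CC(C)(OC)O[C@H]2C#C
F7 | step 16 | phosphonate ester: 23 acylated at the C8 oxygen with 2-[bis(2,2,2-trifluoroethoxy)phosphoryl]propanoyl | C=C1C(=O)O[C@H]2[C@H]1[C@H](OC(=O)C(C)P(=O)(OCC(F)(F)F)OCC(F)(F)F)C[C@]1(C)O[C@H]2C(=C)C=CC1=O
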